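A direct plan would esterify the 4-hydroxyl of 2,4-dihydroxy-6-propylbenzoic acid A1 with 4-hydroxy-2-methoxy-6-propylbenzoic acid A2, activated as 4-hydroxy-2-methoxy-6-propylbenzoyl chloride A3. A2 would be made from A1 by benzylation of the carboxyl and 4-hydroxyl groups to benzyl 4-(benzyloxy)-2-hydroxy-6-propylbenzoate A4, 2-O-methylation to benzyl 4-(benzyloxy)-2-methoxy-6-propylbenzoate A5 and hydrogenolysis. Its weakest steps would be:
- the ester formation between the rings, since the acyl carbon of A3 would be flanked by methoxy and propyl and would meet two phenols and a carboxylate of A1 while A3 itself would carry a free phenol, so that oligomers and mixed anhydrides would be expected;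
- the 2-O-methylation of A4 to A5, which would address the least reactive, hydrogen-bonded hydroxyl;
- the benzylation/hydrogenolysis pair around A4 and A5, which would add operations but no complexity.

The route would cut ring A (the benzoyl ring) instead of the ester. C1 and C6 of ring A, which carry the acyl carbon and the propyl group, are the two alkyne carbons of hex-2-ynoic acid; C2–C5, with the methoxy and hydroxy oxygens already told apart, come from 1-methoxy-3-(trimethylsilyloxy)cyclohexa-1,3-diene. The depside C(=O)–O bond would be made first, while the acyl carbon sits on an unhindered sp carbon of the ynoate. One Diels–Alder/ethene-extrusion (Alder–Rickert) operation would then form two C–C bonds, close and aromatise ring A and fix the 2-methoxy/4-hydroxy pattern. Hindered aroyl transfer, selective O-methylation and all protection of ring A would disappear.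

Key step: step 4

Assumption: 2,4-dihydroxy-6-propylbenzoic acid, hex-2-ynoic acid and 3-methoxycyclohex-2-en-1-one are taken as catalogue chemicals; the target has no stereocentre, and the bridgehead stereocentres of the bicyclic intermediate of the key step (racemic) are lost on aromatisation.

Step 1
Reactants: 1 2,4-dihydroxy-6-propylbenzoic acid
Product: 2 benzyl 2,4-dihydroxy-6-propylbenzoate
Conditions: BnBr (1.05 equiv), KHCO3 (1.2 equiv), DMF, 23 °C, 16 h
Reagents that add atoms: benzyl bromide, BrCc1ccccc1
Why: SN2 O-alkylation of a carboxylate; hydrogencarbonate ionises only the carboxylic acid, so the phenols should stay protonated and unalkylated, and room temperature spares the easily decarboxylated β-resorcylic acid.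

Step 2
Reactants: 2 benzyl 2,4-dihydroxy-6-propylbenzoate; 3 hex-2-ynoic acid
Product: 4 benzyl 4-(hex-2-ynoyloxy)-2-hydroxy-6-propylbenzoate
Conditions: 3 (1.1 equiv), DCC (1.1 equiv), 4-(dimethylamino)pyridine (5 mol%), CH2Cl2, −10 → 23 °C, 4 h
Reagents that add atoms: none
Why: Steglich esterification; the 4-hydroxyl is the more acidic, unhindered phenol whereas the 2-hydroxyl is held in a hydrogen bond to the ester carbonyl, and the acyl carbon of 3 sits on an sp carbon and is unhindered, so one equivalent of activated acid should acylate O-4 only.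

Step 3
Reactants: 5 3-methoxycyclohex-2-en-1-one
Product: 7 1-methoxy-3-(trimethylsilyloxy)cyclohexa-1,3-diene, via lithium dienolate 6 (not isolated)
Conditions: LiN(iPr)2 (1.1 equiv), THF, −78 °C, 45 min; Me3SiCl (1.3 equiv), −78 → 0 °C; pentane, filtration, distillation
Reagents that add atoms: chlorotrimethylsilane, C[Si](C)(C)Cl
Why: Kinetic enolisation of the vinylogous ester at the α'-methylene gives the cross-conjugated lithium dienolate, and O-silylation of it should give diene 7, which carries the methoxy group on a diene terminus and the silyloxy group on an inner diene carbon; no stereocentre is formed.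

Step 4
Reactants: 4 benzyl 4-(hex-2-ynoyloxy)-2-hydroxy-6-propylbenzoate; 7 1-methoxy-3-(trimethylsilyloxy)cyclohexa-1,3-diene
Product: 11 benzyl 2-hydroxy-4-[(4-hydroxy-2-methoxy-6-propylbenzoyl)oxy]-6-propylbenzoate, via 2-O-silyl ether 8 (not isolated), via bicyclo[2.2.2]octadiene adduct 9 (not isolated), via bis-silyl ether 10 (not isolated)
Conditions: N,O-bis(trimethylsilyl)acetamide (1.2 equiv), o-xylene, 60 °C, 1 h; 7 (3 equiv), 165 °C, sealed tube, Ar, 24 h; then 1 M HCl/THF, 23 °C, 1 h
Reagents that add atoms: none
Why: N,O-bis(trimethylsilyl)acetamide first caps the 2-hydroxyl of 4 as silyl ether 8, so that no acidic proton is left to desilylate the diene; 7 and the electron-poor triple bond of 8 then undergo a normal-demand Diels–Alder reaction to bicyclo[2.2.2]octa-2,5-diene 9, which at the same temperature loses ethene by retro-[4+2] cleavage (Alder–Rickert reaction) to give benzene ring A in 10, and dilute acid removes both silyl groups. The closest known reaction type is the Alder–Rickert benzannulation of 1-alkoxy- and 1-alkoxy-3-silyloxycyclohexa-1,3-dienes with alkyl 2-alkynoates to 2-alkoxy-6-alkylbenzoates. Ring A is closed by an intermolecular [4+2] cycloaddition that forms its C1–C2 and C5–C6 bonds, and it is aromatised by cycloreversion, not by oxidation. The two bridgehead stereocentres of 9 arise as a racemate and vanish with the ethano bridge, so no stereocontrol is needed. The step needs one regiochemistry, methoxy ortho and silyloxy para to the acyl carbon: the 1-methoxy group (through the diene) and the 3-silyloxy group (directly) both raise the HOMO coefficient at the unsubstituted terminus C4 of 7, which bonds to the propyl-bearing β-carbon of the ynoate, and the smaller steric clash of that pairing points the same way. Chemoselectivity rests on the ynoate being the only electron-poor π bond, the benzyl ester, the aryl ester and both arenes being inert to a thermal cycloaddition.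

Step 5
Reactants: 11 benzyl 2-hydroxy-4-[(4-hydroxy-2-methoxy-6-propylbenzoyl)oxy]-6-propylbenzoate
Product: 12 2-hydroxy-4-[(4-hydroxy-2-methoxy-6-propylbenzoyl)oxy]-6-propylbenzoic acid
Conditions: H2 (1 atm), Pd on carbon (10 wt% Pd), EtOAc, 23 °C, 2 h; filter; evaporate below 30 °C
Reagents that add atoms: none
Why: Catalytic hydrogenolysis of the benzylic C–O bond should free the carboxylic acid under neutral conditions that leave the depside aryl ester, the aryl methyl ether and the decarboxylation-prone salicylic acid untouched.

Compound list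
1 | 2,4-dihydroxy-6-propylbenzoic acid | CCCc1cc(O)cc(O)c1C(=O)O | starting material
2 | benzyl 2,4-dihydroxy-6-propylbenzoate | CCCc1cc(O)cc(O)c1C(=O)OCc1ccccc1 | intermediate
3 | hex-2-ynoic acid | CCCC#CC(=O)O | starting material
4 | benzyl 4-(hex-2-ynoyloxy)-2-hydroxy-6-propylbenzoate | CCCC#CC(=O)Oc1cc(O)c(C(=O)OCc2ccccc2)c(CCC)c1 | intermediate
5 | 3-methoxycyclohex-2-en-1-one | COC1=CC(=O)CCC1 | starting material
6 | lithium 5-methoxycyclohexa-1,5-dien-1-olate | [Li+].[O-]C1=CCCC(OC)=C1 | intermediate
7 | 1-methoxy-3-(trimethylsilyloxy)cyclohexa-1,3-diene | COC1=CC(O[Si](C)(C)C)=CCC1 | intermediate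
8 | benzyl 4-(hex-2-ynoyloxy)-6-propyl-2-(trimethylsilyloxy)benzoate | CCCC#CC(=O)Oc1cc(O[Si](C)(C)C)c(C(=O)OCc2ccccc2)c(CCC)c1 | intermediate
9 | benzyl 4-{[1-methoxy-3-propyl-5-(trimethylsilyloxy)bicyclo[2.2.2]octa-2,5-diene-2-carbonyl]oxy}-6-propyl-2-(trimethylsilyloxy)benzoate (racemic) | COC12CCC(C(O[Si](C)(C)C)=C1)C(CCC)=C2C(=O)Oc1cc(O[Si](C)(C)C)c(C(=O)OCc2ccccc2)c(CCC)c1 | intermediate
10 | benzyl 4-{[2-methoxy-6-propyl-4-(trimethylsilyloxy)benzoyl]oxy}-6-propyl-2-(trimethylsilyloxy)benzoate | CCCc1cc(OC(=O)c2c(CCC)cc(O[Si](C)(C)C)cc2OC)cc(O[Si](C)(C)C)c1C(=O)OCc1ccccc1 | intermediate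
11 | benzyl 2-hydroxy-4-[(4-hydroxy-2-methoxy-6-propylbenzoyl)oxy]-6-propylbenzoate | CCCc1cc(OC(=O)c2c(CCC)cc(O)cc2OC)cc(O)c1C(=O)OCc1ccccc1 | intermediate
12 | 2-hydroxy-4-[(4-hydroxy-2-methoxy-6-propylbenzoyl)oxy]-6-propylbenzoic acid | CCCc1cc(OC(=O)c2c(CCC)cc(O)cc2OC)cc(O)c1C(=O)O | target

Total step count: 5. Longest linear sequence: 4 steps (steps 1, 2, 4 and 5).

Steps most likely to fail

Step 4 (key step). The cycloaddition to the β-propyl ynoate may be slower than the thermal 1,5-hydrogen shift in diene 7, which would scramble the oxygen pattern, or slower than silyl migration and decomposition at 165 °C. The fallback would set out from silyl ether 8 and replace the cyclic diene by an acyclic ketene-acetal diene, so that aromatisation no longer depends on a cycloreversion. 4,4-Dimethoxybut-3-en-2-one F1 would be made by acylation of 1,1-dimethoxyethene with acetyl chloride, and converted with LiN(iPr)2 and Me3SiCl into 1,1-dimethoxy-3-(trimethylsilyloxy)buta-1,3-diene F2. This more nucleophilic diene should add to 8 near 110 °C in toluene with the same orientation (CH2 terminus to the propyl-bearing carbon). The adduct, benzyl 4-{[6,6-dimethoxy-2-propyl-4-(trimethylsilyloxy)cyclohexa-1,4-diene-1-carbonyl]oxy}-6-propyl-2-(trimethylsilyloxy)benzoate F3, would aromatise by 1,4-elimination of methanol. This gives bis-silyl ether 10, where the route is rejoined before the same acid work-up.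

Step 2. The phenol or the pyridine catalyst may add in conjugate fashion to the activated ynoic acid, the O-acylisourea may rearrange to an N-acylurea, or both hydroxyls may be acylated. The fallback would set out from 2 and 3 and change from nucleophile-catalysed to acid-mediated acylation. Acid 3 would be treated with (CF3CO)2O in toluene at 0–23 °C to give hex-2-ynoic trifluoroacetic anhydride F4. This acylates the free 4-hydroxyl of 2 with no base, phenoxide or nucleophilic catalyst present, and the route is rejoined at 4.

Step 1. The 4-hydroxyl may be benzylated beside the carboxylate, and the β-resorcylic acid may lose CO2 in DMF. The fallback would set out from 1 and introduce benzyl as a nucleophile instead of an electrophile. Acetone, (CF3CO)2O and CF3CO2H would tie the carboxyl and 2-hydroxyl groups together as 7-hydroxy-2,2-dimethyl-5-propyl-4H-1,3-benzodioxin-4-one F5. Opening of its acyl carbon with NaOCH2Ph (benzyl alcohol, NaH, THF, 0 °C) would release acetone and give 2, where the route is rejoined; no phenol can be benzylated in this sequence.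

Further compounds
F1 | step 4 | 4,4-dimethoxybut-3-en-2-one | CC(=O)C=C(OC)OC
F2 | step 4 | 1,1-dimethoxy-3-(trimethylsilyloxy)buta-1,3-diene | COC(OC)=CC(=C)O[Si](C)(C)C
F3 | step 4 | benzyl 4-{[6,6-dimethoxy-2-propyl-4-(trimethylsilyloxy)cyclohexa-1,4-diene-1-carbonyl]oxy}-6-propyl-2-(trimethylsilyloxy)benzoate | CCCC1=C(C(=O)Oc2cc(O[Si](C)(C)C)c(C(=O)OCc3ccccc3)c(CCC)c2)C(OC)(OC)C=C(O[Si](C)(C)C)C1
F4 | step 2 | hex-2-ynoic trifluoroacetic anhydride | CCCC#CC(=O)OC(=O)C(F)(F)F
F5 | step 1 | 7-hydroxy-2,2-dimethyl-5-propyl-4H-1,3-benzodioxin-4-one | CCCc1cc(O)cc2OC(C)(C)OC(=O)c12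
A1 | direct plan | 2,4-dihydroxy-6-propylbenzoic acid | CCCc1cc(O)cc(O)c1C(=O)O
A2 | direct plan | 4-hydroxy-2-methoxy-6-propylbenzoic acid | CCCc1cc(O)cc(OC)c1C(=O)O
A3 | direct plan | 4-hydroxy-2-methoxy-6-propylbenzoyl chloride | CCCc1cc(O)cc(OC)c1C(=O)Cl
A4 | direct plan | benzyl 4-(benzyloxy)-2-hydroxy-6-propylbenzoate | CCCc1cc(OCc2ccccc2)cc(O)c1C(=O)OCc1ccccc1
A5 | direct plan | benzyl 4-(benzyloxy)-2-methoxy-6-propylbenzoate | CCCc1cc(OCc2ccccc2)cc(OC)c1C(=O)OCc1ccccc1
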